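**Plan**

- Retrosynthesis: the C3 hydroxymethyl group is taken back to a methyl ester, with the acetyl group masked as a dioxolane and the syringyl phenol as a MOM ether. The C2–C3 bond of the dihydrofuran is then cut, leaving an achiral α-diazo arylacetate whose ring A oxygen (O1) carries the syringyl-type benzyl group. Finally the O1–CH2 ether bond and the ring A–CH2CO2Me bond are cut.
- Enabling feature: C3 is bonded to ring A (at C3a) and to an ester-level carbon (the later CH2OH), and C2 is a benzylic carbon on O1. A metal carbene on C3 therefore sits 1,5 to a C–H bond of the O1–CH2–aryl group, and inserting into it forms C2–C3 and the ring O1–C2–C3–C3a–C7a at once.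
- Forward: the two aromatic pieces are prepared (steps 1–2 and 3–4) and joined at O1 by Mitsunobu etherification. The acetate arm is attached by palladium-catalysed coupling of a zinc enolate, diazo transfer follows, and the carbene C–H insertion closes the only new ring.
- Stereochemistry: C2 (S) comes from the chiral dirhodium carboxylate, which selects one enantiotopic benzylic hydrogen. The insertion gives the cis ester; C3 is then equilibrated to the trans ester with base before reduction, which gives 2S,3R in the target.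

Key step: step 8

Assumption: the sense of induction is taken from the parent 2-benzyloxyphenyl diazoacetates, where the S-configured tert-leucinate catalyst leads to the 2R series, so the R-configured catalyst is specified for 2S; were the sense reversed on this substrate, the mirror-image catalyst would be used with nothing else changed.

**Route**

Step 1
Reactants: 1 syringaldehyde
Product: 2 3,5-dimethoxy-4-(methoxymethoxy)benzaldehyde
Conditions: MOMCl, iPr2NEt, CH2Cl2, 0 °C to rt
Reagents that add atoms: chloromethyl methyl ether (MOMCl), COCCl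
Why: O-alkylation of the phenol with the reactive α-chloro ether (MOM protection) gives an acetal that should withstand hydride, zinc enolate, base and carbene chemistry and fall in the final acid step together with the ketal.

Step 2
Reactants: 2 3,5-dimethoxy-4-(methoxymethoxy)benzaldehyde
Product: 3 [3,5-dimethoxy-4-(methoxymethoxy)phenyl]methanol
Conditions: NaBH4, MeOH, 0 °C
Reagents that add atoms: none
Why: Borohydride reduction of the aryl aldehyde to the benzylic alcohol is chemoselective, and the MOM acetal is inert to it.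

Step 3
Reactants: 4 acetovanillone
Product: 5 1-(4-hydroxy-3-iodo-5-methoxyphenyl)ethan-1-one
Conditions: NIS, TsOH·H2O (cat.), MeCN, rt
Reagents that add atoms: N-iodosuccinimide (NIS), O=C1CCC(=O)N1I
Why: Electrophilic aromatic iodination is directed by the free phenol to its only open ortho position, the para position being blocked by the acetyl group.

Step 4
Reactants: 5 1-(4-hydroxy-3-iodo-5-methoxyphenyl)ethan-1-one
Product: 6 2-iodo-6-methoxy-4-(2-methyl-1,3-dioxolan-2-yl)phenol
Conditions: ethylene glycol, TsOH·H2O (cat.), toluene, reflux, Dean–Stark; Et3N quench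
Reagents that add atoms: ethylene glycol, OCCO
Why: Acid-catalysed ketalisation with azeotropic removal of water masks the ketone against the zinc enolate of step 6 and the hydride of step 10, and quenching with Et3N before work-up (with base-washed silica) should preserve the acid-labile p-hydroxyaryl ketal.

Step 5
Reactants: 6 2-iodo-6-methoxy-4-(2-methyl-1,3-dioxolan-2-yl)phenol; 3 [3,5-dimethoxy-4-(methoxymethoxy)phenyl]methanol
Product: 7 2-(4-{[3,5-dimethoxy-4-(methoxymethoxy)phenyl]methoxy}-3-iodo-5-methoxyphenyl)-2-methyl-1,3-dioxolane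
Conditions: PPh3, DIAD, THF, 0 °C to rt
Reagents that add atoms: none
Why: Mitsunobu etherification of an acidic ortho-iodophenol with a primary benzylic alcohol forms the O1–CH2 bond under neutral conditions that leave the ketal and the MOM acetal untouched.

Step 6
Reactants: 7 2-(4-{[3,5-dimethoxy-4-(methoxymethoxy)phenyl]methoxy}-3-iodo-5-methoxyphenyl)-2-methyl-1,3-dioxolane; 8 methyl bromoacetate
Product: 10 methyl 2-[2-{[3,5-dimethoxy-4-(methoxymethoxy)phenyl]methoxy}-3-methoxy-5-(2-methyl-1,3-dioxolan-2-yl)phenyl]acetate, via (2-methoxy-2-oxoethyl)zinc bromide 9 (not isolated)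
Conditions: Zn dust (TMSCl-activated), THF, 40 °C; then 7, Pd2(dba)3 (2.5 mol%), XPhos (10 mol%), THF, 60 °C
Reagents that add atoms: none
Why: Negishi-type α-arylation of a Reformatsky reagent (oxidative addition of the aryl iodide to zerovalent palladium, transmetallation with the zinc enolate, reductive elimination) should give the arylacetate, the ketal, MOM ether and benzyl ether being inert to the organozinc.

Step 7
Reactants: 10 methyl 2-[2-{[3,5-dimethoxy-4-(methoxymethoxy)phenyl]methoxy}-3-methoxy-5-(2-methyl-1,3-dioxolan-2-yl)phenyl]acetate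
Product: 11 methyl 2-diazo-2-[2-{[3,5-dimethoxy-4-(methoxymethoxy)phenyl]methoxy}-3-methoxy-5-(2-methyl-1,3-dioxolan-2-yl)phenyl]acetate
Conditions: p-ABSA, DBU, MeCN, 0 °C to rt
Reagents that add atoms: 4-acetamidobenzenesulfonyl azide (p-ABSA), CC(=O)Nc1ccc(cc1)S(=O)(=O)N=[N+]=[N-]
Why: Regitz diazo transfer to the benzylic ester methylene through the DBU-generated enolate is the standard entry to aryldiazoacetates and touches no other group.

Step 8
Reactants: 11 methyl 2-diazo-2-[2-{[3,5-dimethoxy-4-(methoxymethoxy)phenyl]methoxy}-3-methoxy-5-(2-methyl-1,3-dioxolan-2-yl)phenyl]acetate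
Product: 12 methyl (2S,3R)-2-[3,5-dimethoxy-4-(methoxymethoxy)phenyl]-7-methoxy-5-(2-methyl-1,3-dioxolan-2-yl)-2,3-dihydro-1-benzofuran-3-carboxylate (cis)
Conditions: Rh2(R-PTTL)4 [dirhodium tetrakis(N-phthaloyl-(R)-tert-leucinate)] (2 mol%), toluene, −78 °C, slow addition of 11
Reagents that add atoms: none
Why: The divalent rhodium carboxylate dimer expels N2 from 11 to give an electrophilic rhodium carbene at the future C3, which inserts into a C–H bond of the ArO–CH2 group through a three-centre, hydride-transfer-like transition state and so forms the C2–C3 bond. The closest known reaction type is the enantioselective intramolecular C–H insertion of methyl 2-(2-benzyloxyphenyl)-2-diazoacetates with phthalimide-protected amino acid dirhodium carboxylates, which gives cis-2-aryl-2,3-dihydrobenzofuran-3-carboxylates. The dihydrofuran ring closes by 1,5 C–H insertion, the carbene carbon and the ether methylene being linked through C3a, C7a and O1 in a five-membered transition state. C2 is fixed by the chiral carboxylate ligands, which differentiate the two enantiotopic benzylic hydrogens, and C3 arises cis to the aryl group under kinetic control (it is corrected in step 9). The step needs site selectivity for this methylene over the methoxy, MOM and dioxolane C–H bonds and over carbene dimerisation or aromatic addition; the methylene is the only C–H bond 1,5 to the carbene, it is activated by the adjacent oxygen and the electron-rich aryl group, and low temperature with slow addition should suppress bimolecular paths.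

Step 9
Reactants: 12 methyl (2S,3R)-2-[3,5-dimethoxy-4-(methoxymethoxy)phenyl]-7-methoxy-5-(2-methyl-1,3-dioxolan-2-yl)-2,3-dihydro-1-benzofuran-3-carboxylate (cis)
Product: 13 methyl (2S,3S)-2-[3,5-dimethoxy-4-(methoxymethoxy)phenyl]-7-methoxy-5-(2-methyl-1,3-dioxolan-2-yl)-2,3-dihydro-1-benzofuran-3-carboxylate (trans)
Conditions: NaOMe (0.3 equiv), MeOH/THF, rt
Reagents that add atoms: none
Why: Base-mediated epimerisation through the ester enolate should place the ester trans to the C2 aryl group (the thermodynamic isomer), while the C2–O1 bond lies close to the nodal plane of the endocyclic enolate so that β-elimination is stereoelectronically disfavoured and C2 stays intact.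

Step 10
Reactants: 13 methyl (2S,3S)-2-[3,5-dimethoxy-4-(methoxymethoxy)phenyl]-7-methoxy-5-(2-methyl-1,3-dioxolan-2-yl)-2,3-dihydro-1-benzofuran-3-carboxylate (trans)
Product: 14 [(2S,3R)-2-[3,5-dimethoxy-4-(methoxymethoxy)phenyl]-7-methoxy-5-(2-methyl-1,3-dioxolan-2-yl)-2,3-dihydro-1-benzofuran-3-yl]methanol (trans)
Conditions: LiAlH4, THF, 0 °C
Reagents that add atoms: none
Why: Hydride reduction of the methyl ester gives the primary alcohol while the dioxolane shields the ketone, and neither stereocentre is affected (the C3 descriptor changes only through the priority rules).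

Step 11
Reactants: 14 [(2S,3R)-2-[3,5-dimethoxy-4-(methoxymethoxy)phenyl]-7-methoxy-5-(2-methyl-1,3-dioxolan-2-yl)-2,3-dihydro-1-benzofuran-3-yl]methanol (trans)
Product: 15 1-[(2S,3R)-2-(4-hydroxy-3,5-dimethoxyphenyl)-3-(hydroxymethyl)-7-methoxy-2,3-dihydro-1-benzofuran-5-yl]ethan-1-one
Conditions: 2 M aq. HCl, THF, 40 °C
Reagents that add atoms: water, O
Why: Acid-catalysed hydrolysis of both acetals (dioxolane and MOM ether) should release the aryl ketone and the phenol in one operation, and since C3 is no longer epimerisable and the trans ring is the thermodynamic one, the configuration should be retained.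

**Compound list**

1 | syringaldehyde | COc1cc(C=O)cc(OC)c1O | starting material
2 | 3,5-dimethoxy-4-(methoxymethoxy)benzaldehyde | COCOc1c(OC)cc(C=O)cc1OC | intermediate
3 | [3,5-dimethoxy-4-(methoxymethoxy)phenyl]methanol | COCOc1c(OC)cc(CO)cc1OC | intermediate
4 | acetovanillone | CC(=O)c1ccc(O)c(OC)c1 | starting material
5 | 1-(4-hydroxy-3-iodo-5-methoxyphenyl)ethan-1-one | CC(=O)c1cc(I)c(O)c(OC)c1 | intermediate
6 | 2-iodo-6-methoxy-4-(2-methyl-1,3-dioxolan-2-yl)phenol | COc1cc(C2(C)OCCO2)cc(I)c1O | intermediate
7 | 2-(4-{[3,5-dimethoxy-4-(methoxymethoxy)phenyl]methoxy}-3-iodo-5-methoxyphenyl)-2-methyl-1,3-dioxolane | COCOc1c(OC)cc(COc2c(I)cc(C3(C)OCCO3)cc2OC)cc1OC | intermediate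
8 | methyl bromoacetate | COC(=O)CBr | starting material
9 | (2-methoxy-2-oxoethyl)zinc bromide (Reformatsky reagent, not isolated) | COC(=O)C[Zn]Br | intermediate
10 | methyl 2-[2-{[3,5-dimethoxy-4-(methoxymethoxy)phenyl]methoxy}-3-methoxy-5-(2-methyl-1,3-dioxolan-2-yl)phenyl]acetate | COC(=O)Cc1cc(C2(C)OCCO2)cc(OC)c1OCc1cc(OC)c(OCOC)c(OC)c1 | intermediate
11 | methyl 2-diazo-2-[2-{[3,5-dimethoxy-4-(methoxymethoxy)phenyl]methoxy}-3-methoxy-5-(2-methyl-1,3-dioxolan-2-yl)phenyl]acetate | COC(=O)C(=[N+]=[N-])c1cc(C2(C)OCCO2)cc(OC)c1OCc1cc(OC)c(OCOC)c(OC)c1 | intermediate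
12 | methyl (2S,3R)-2-[3,5-dimethoxy-4-(methoxymethoxy)phenyl]-7-methoxy-5-(2-methyl-1,3-dioxolan-2-yl)-2,3-dihydro-1-benzofuran-3-carboxylate (cis) | COCOc1c(OC)cc([C@H]2Oc3c(OC)cc(C4(C)OCCO4)cc3[C@H]2C(=O)OC)cc1OC | intermediate
13 | methyl (2S,3S)-2-[3,5-dimethoxy-4-(methoxymethoxy)phenyl]-7-methoxy-5-(2-methyl-1,3-dioxolan-2-yl)-2,3-dihydro-1-benzofuran-3-carboxylate (trans) | COCOc1c(OC)cc([C@H]2Oc3c(OC)cc(C4(C)OCCO4)cc3[C@@H]2C(=O)OC)cc1OC | intermediate
14 | [(2S,3R)-2-[3,5-dimethoxy-4-(methoxymethoxy)phenyl]-7-methoxy-5-(2-methyl-1,3-dioxolan-2-yl)-2,3-dihydro-1-benzofuran-3-yl]methanol (trans) | COCOc1c(OC)cc([C@H]2Oc3c(OC)cc(C4(C)OCCO4)cc3[C@@H]2CO)cc1OC | intermediate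
15 | 1-[(2S,3R)-2-(4-hydroxy-3,5-dimethoxyphenyl)-3-(hydroxymethyl)-7-methoxy-2,3-dihydro-1-benzofuran-5-yl]ethan-1-one | COc1cc([C@H]2Oc3c(OC)cc(C(C)=O)cc3[C@@H]2CO)cc(OC)c1O | target

**Step count**

Total steps: 11. Longest linear sequence: 9 steps (steps 3–11, from acetovanillone).

**Steps most likely to fail**

1. Step 8. The catalyst may discriminate poorly between the two enantiotopic benzylic hydrogens of this doubly ortho-flanked, very electron-rich ether, or the carbene may be lost to dimerisation before it inserts. The fallback adds auxiliary control to catalyst control. Setting out from 10, saponification (LiOH, THF/H2O) should give the arylacetic acid F1. Esterification (EDC·HCl, DMAP, CH2Cl2) with (2S)-2-hydroxy-1-(pyrrolidin-1-yl)propan-1-one gives the lactamide ester F2, and diazo transfer (p-ABSA, DBU, MeCN) gives the diazo lactamide ester F3. Insertion with Rh2(DOSP)4 (dirhodium tetrakis[N-(4-dodecylbenzenesulfonyl)prolinate]) in CH2Cl2 is a chiral-ester/chiral-catalyst combination known to deliver trans-2-aryl-2,3-dihydrobenzofuran-3-carboxylates directly, and is expected to give the trans auxiliary ester F4. The auxiliary and catalyst enantiomers are chosen as the matched pair for 2S (written here with the S-lactamide), and any minor diastereomer would be removed by chromatography. LiBH4 in THF then cleaves the auxiliary reductively, and the route is rejoined at 14.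

2. Step 6. Transmetallation at the ortho-alkoxy arylpalladium iodide may be slow, allowing protodeiodination, and the zinc enolate may self-condense. The fallback sets out from 7: copper-catalysed arylation of dimethyl malonate (CuI, 2-picolinic acid, Cs2CO3, dioxane, 70 °C) should give the aryl malonate F5, and Krapcho demethoxycarbonylation (LiCl, H2O, DMSO, 130 °C) returns to the route at 10.

3. Step 9. The ester enolate may expel the ring A phenoxide by β-elimination, which would erase C2, or the equilibration may stop short of the trans isomer. The fallback moves the epimerisation to the aldehyde oxidation level. From 12, DIBAL-H (toluene, −78 °C) should give the cis aldehyde F6. This much more acidic compound is equilibrated with catalytic DBU in CH2Cl2 at 0 °C to the trans aldehyde F7, and NaBH4 in MeOH then gives 14, bypassing 13.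

Further compounds
F1 | step 8 | 2-[2-{[3,5-dimethoxy-4-(methoxymethoxy)phenyl]methoxy}-3-methoxy-5-(2-methyl-1,3-dioxolan-2-yl)phenyl]acetic acid | OC(=O)Cc1cc(C2(C)OCCO2)cc(OC)c1OCc1cc(OC)c(OCOC)c(OC)c1
F2 | step 8 | (2S)-1-oxo-1-(pyrrolidin-1-yl)propan-2-yl 2-[2-{[3,5-dimethoxy-4-(methoxymethoxy)phenyl]methoxy}-3-methoxy-5-(2-methyl-1,3-dioxolan-2-yl)phenyl]acetate | C[C@H](OC(=O)Cc1cc(C2(C)OCCO2)cc(OC)c1OCc1cc(OC)c(OCOC)c(OC)c1)C(=O)N1CCCC1
F3 | step 8 | (2S)-1-oxo-1-(pyrrolidin-1-yl)propan-2-yl 2-diazo-2-[2-{[3,5-dimethoxy-4-(methoxymethoxy)phenyl]methoxy}-3-methoxy-5-(2-methyl-1,3-dioxolan-2-yl)phenyl]acetate | C[C@H](OC(=O)C(=[N+]=[N-])c1cc(C2(C)OCCO2)cc(OC)c1OCc1cc(OC)c(OCOC)c(OC)c1)C(=O)N1CCCC1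
F4 | step 8 | (2S)-1-oxo-1-(pyrrolidin-1-yl)propan-2-yl (2S,3S)-2-[3,5-dimethoxy-4-(methoxymethoxy)phenyl]-7-methoxy-5-(2-methyl-1,3-dioxolan-2-yl)-2,3-dihydro-1-benzofuran-3-carboxylate (trans) | COCOc1c(OC)cc([C@H]2Oc3c(OC)cc(C4(C)OCCO4)cc3[C@@H]2C(=O)O[C@@H](C)C(=O)N2CCCC2)cc1OC
F5 | step 6 | dimethyl 2-[2-{[3,5-dimethoxy-4-(methoxymethoxy)phenyl]methoxy}-3-methoxy-5-(2-methyl-1,3-dioxolan-2-yl)phenyl]propanedioate | COC(=O)C(C(=O)OC)c1cc(C2(C)OCCO2)cc(OC)c1OCc1cc(OC)c(OCOC)c(OC)c1
F6 | step 9 | (2S,3R)-2-[3,5-dimethoxy-4-(methoxymethoxy)phenyl]-7-methoxy-5-(2-methyl-1,3-dioxolan-2-yl)-2,3-dihydro-1-benzofuran-3-carbaldehyde (cis) | COCOc1c(OC)cc([C@H]2Oc3c(OC)cc(C4(C)OCCO4)cc3[C@H]2C=O)cc1OC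
F7 | step 9 | (2S,3S)-2-[3,5-dimethoxy-4-(methoxymethoxy)phenyl]-7-methoxy-5-(2-methyl-1,3-dioxolan-2-yl)-2,3-dihydro-1-benzofuran-3-carbaldehyde (trans) | COCOc1c(OC)cc([C@H]2Oc3c(OC)cc(C4(C)OCCO4)cc3[C@@H]2C=O)cc1OC
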